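I start from the amounts: this flask holds as much protic impurity as free monomer, with pre-initiator at 0.34 mol%.

    free monomer + initiator → living end + monomer in chains (k1 = 0.0491 M⁻¹ min⁻¹)
    free monomer + living end → monomer in chains + living end, rate k2*[living end]*[free monomer] (k2 = 74.7 M⁻¹ min⁻¹)
    free monomer → uncatalysed product (k3 = 7.57 × 10⁻⁵ min⁻¹)
    protic impurity + free monomer → quenched substrate (k4 = 0.318 M⁻¹ min⁻¹)
    pre-initiator → initiator (k5 = 0.00275 min⁻¹)

free monomer 0.050 M; protic impurity 0.0500 M; pre-initiator 0.34 mol%; time 12 h

- the average divides the monomer in chains by the number of chains begun, living and dead together
- run time (flask): 12 h

1. average number of monomer units in a chain (chains begun, living or dead) at 12 h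
2. part of the free monomer that has reacted at 12 h

I ask first what the end state must be. The reacted part of the free monomer cannot pass 100%, and I find no lower ceiling by hand. For a floor I take the quench by itself, the step in which protic impurity and free monomer react one for one, and I reckon what I call the quench time (the second-order half-life of an equimolar pair), one over the product of the rate constant of that step and the common charge, 1.05 h. With that step alone, two partners charged equally come down to half of their charge in one quench time. With that step alone, the part left after any time is one over one plus the time counted in quench times, so 12 h leaves 8.03%. The other steps take free monomer as well, and what they take leaves the impurity in excess, so free monomer stands no higher than that. Counting the uncatalysed step, whose half-life of 150 h is long against the run, puts the floor at 92.2%. For the chain length I have no bracket.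

The forecast gives 94.9%, between 94% and 95.7%, inside my bracket, and 170 units, between 150 and 190, holding that the “equimolar impurity consumes most of the monomer”.

The flask gives 96.2% and 159 units. After 0.849 h the quench uses free monomer 130 times as fast as the growth of chains does, and at 12.0 h that ratio is down to 1.2. The free monomer left in this flask is 3.8% against the 8.03% of the quench time, and in the neighbour flask, same charges left until 5.0 h, it is 15% against 17.4%.

The constants used here are made up; the run is a simulation.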